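Locants: five-membered ring C1 (triene-bearing), C2, C3, C4 (spiro), C5; six-membered ring C4, C6–C10. Everything rests on cutting C4–C6. In the target the C5 hydroxyl and the C4–C6 bond are anti across C4–C5, and C10 is oxygenated next to C4: the imprint of a C4–C5 epoxide opened by a carbon migrating from C10. One operation, hydroxyl-directed epoxidation then Lewis acid, expands a cyclopentanol into the cyclohexanone, forms C4–C6 and sets C4 and C5. Its substrate is the tertiary alcohol from a 3-(silyloxymethyl)cyclopentenyllithium and trans-2-allyl-3-isopropenylcyclopentanone; allyl, isopropenyl and the arm later become hydroxypropyl chain, enal and triene.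

Key step: step 7

Remarks
- Assumption: in steps 1 and 2 the antipode of the ferrocenyl diphosphine is chosen by a short screen so that the 3S centre (step 1) and the 3R centre (step 2) result.
- Compounds 20–23 are carried as mixtures of epimers at the 1-hydroxyethyl carbinol, which is erased in step 14.
- The arm keeps a tert-butyldimethylsilyl ether through step 7 on purpose: it is bulky, its oxygen is a poor nucleophile towards a C4 cation, and it can later be removed selectively.

Step 1
Reactants: 1 cyclopent-2-en-1-one; 2 isopropenylmagnesium bromide; 3 allyl bromide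
Product: 5 (2R,3S)-2-allyl-3-(prop-1-en-2-yl)cyclopentan-1-one, via magnesium enolate 4 (not isolated)
Conditions: CuBr·SMe2 (5 mol%), 1-[2-(diphenylphosphino)ferrocenyl]ethyldicyclohexylphosphine (6 mol%), t-BuOMe, −75 °C; then 3, DMPU, −75 → 0 °C
Reagents that add atoms: none
Why: Copper-catalysed asymmetric conjugate addition of the Grignard reagent should set C3 under ligand control, and alkylation of the regiodefined magnesium enolate anti to the new isopropenyl group (conjugate addition–enolate trapping) should set C2 trans to it.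

Step 2
Reactants: 1 cyclopent-2-en-1-one; 6 (chloromethyl)(isopropoxy)dimethylsilane
Product: 9 (3R)-3-{[isopropoxy(dimethyl)silyl]methyl}cyclopent-1-en-1-yl trifluoromethanesulfonate, via Grignard reagent 7 (not isolated), via magnesium enolate 8 (not isolated)
Conditions: 6, Mg, Et2O, reflux; then 1, CuBr·SMe2 (5 mol%), 1-[2-(diphenylphosphino)ferrocenyl]ethyldicyclohexylphosphine (6 mol%), t-BuOMe, −75 °C; then N-(5-chloropyridin-2-yl)triflimide, −75 → 0 °C
Reagents that add atoms: N-(5-chloropyridin-2-yl)-1,1,1-trifluoro-N-[(trifluoromethyl)sulfonyl]methanesulfonamide, FC(F)(F)S(=O)(=O)N(c1ccc(Cl)cn1)S(=O)(=O)C(F)(F)F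
Why: Copper-catalysed asymmetric conjugate addition of the silylmethyl Grignard reagent (a masked hydroxymethyl anion) should set the 3R centre by ligand control, and O-sulfonylation of the magnesium enolate (enolate trapping) fixes the double bond between the carbonyl carbon and C2.

Step 3
Reactants: 9 (3R)-3-{[isopropoxy(dimethyl)silyl]methyl}cyclopent-1-en-1-yl trifluoromethanesulfonate
Product: 10 (3R)-3-(hydroxymethyl)cyclopent-1-en-1-yl trifluoromethanesulfonate
Conditions: H2O2 (30% aq.), KF, KHCO3, THF/MeOH, 0 °C → rt
Reagents that add atoms: hydrogen peroxide, OO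
Why: Tamao–Fleming oxidation of the alkoxysilane should turn the C–Si bond into C–OH under bicarbonate-buffered conditions mild enough for the enol triflate, and the stereocentre is not touched.

Step 4
Reactants: 10 (3R)-3-(hydroxymethyl)cyclopent-1-en-1-yl trifluoromethanesulfonate
Product: 11 (3R)-3-({[tert-butyl(dimethyl)silyl]oxy}methyl)cyclopent-1-en-1-yl trifluoromethanesulfonate
Conditions: TBSCl, imidazole, CH2Cl2, 0 °C → rt
Reagents that add atoms: tert-butyl(chloro)dimethylsilane, CC(C)(C)[Si](C)(C)Cl
Why: Silylation of an unhindered primary alcohol installs the bulky ether that is to shield one face of the cyclopentene in step 7.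

Step 5
Reactants: 11 (3R)-3-({[tert-butyl(dimethyl)silyl]oxy}methyl)cyclopent-1-en-1-yl trifluoromethanesulfonate
Product: 12 tert-butyl(dimethyl){[(1R)-3-(trimethylstannyl)cyclopent-2-en-1-yl]methoxy}silane
Conditions: (Me3Sn)2, Pd(PPh3)4 (5 mol%), LiCl, THF, 65 °C
Reagents that add atoms: hexamethylditin, C[Sn](C)(C)[Sn](C)(C)C
Why: Palladium-catalysed stannylation of the enol triflate (oxidative addition, Sn–Sn transmetalation, reductive elimination; Stille-type) should exchange triflate for tin without moving the double bond.

Step 6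
Reactants: 12 tert-butyl(dimethyl){[(1R)-3-(trimethylstannyl)cyclopent-2-en-1-yl]methoxy}silane; 5 (2R,3S)-2-allyl-3-(prop-1-en-2-yl)cyclopentan-1-one
Product: 14 (1S,2R,3S)-2-allyl-1-[(3R)-3-({[tert-butyl(dimethyl)silyl]oxy}methyl)cyclopent-1-en-1-yl]-3-(prop-1-en-2-yl)cyclopentan-1-ol, via alkenyllithium 13 (not isolated)
Conditions: MeLi, THF, −78 °C; then 5, LaCl3·2LiCl, THF, −78 °C
Reagents that add atoms: none
Why: Tin–lithium exchange followed by 1,2-addition to the ketone, which the lanthanum salt activates against enolisation, should place the alkenyl group anti to the neighbouring allyl group (hydroxyl cis to allyl), although either carbinol epimer would serve because this carbon becomes trigonal in step 7, and material from the minor enantiomer of 5 or 12 ends up as separable diastereomers.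

Step 7
Reactants: 14 (1S,2R,3S)-2-allyl-1-[(3R)-3-({[tert-butyl(dimethyl)silyl]oxy}methyl)cyclopent-1-en-1-yl]-3-(prop-1-en-2-yl)cyclopentan-1-ol
Product: 16 (1S,4S,5S,6R,7S)-6-allyl-1-({[tert-butyl(dimethyl)silyl]oxy}methyl)-5-hydroxy-7-(prop-1-en-2-yl)spiro[4.5]decan-10-one (route locants with C4 as spiro atom), via epoxy alcohol 15 (not isolated)
Conditions: VO(acac)2 (5 mol%), t-BuOOH, CH2Cl2, 0 °C; then BF3·OEt2, −78 °C
Reagents that add atoms: tert-butyl hydroperoxide, CC(C)(C)OO
Why: The tertiary alkoxide binds the pentavalent vanadium tert-butylperoxo species, which passes oxygen only to the C4=C5 alkene of the allylic alcohol; BF3 then coordinates the epoxide oxygen, the tertiary C4–O bond ionises and C6 shifts from C10 to C4 while the C10 hydroxyl becomes the carbonyl. The closest known reaction type is the Lewis acid semipinacol rearrangement of 2,3-epoxy alcohols of 1-(cycloalkenyl)cycloalkanols to spirocyclic β-hydroxy ketones. The six-membered ring is closed by ring expansion through this 1,2-alkyl shift (the ring C10, C6, C7, C8, C9 takes up C4), not by an end-to-end cyclisation. C5 is set by the face of epoxidation, which should be the one opposite the C1 silyloxymethyl arm, and C4 is set by the migration, which enters anti to the departing epoxide oxygen so that C4–C6 ends trans to the C5 hydroxyl, with C6 keeping its configuration. The step needs chemoselectivity (hydroxyl direction leaves allyl and isopropenyl untouched), facial selectivity (the C1 arm) and migration of C6 in preference to C9 (the more substituted carbon carries positive charge better and can reach the antiperiplanar position in either carbinol epimer). Low temperature and the bulky, weakly basic silyl ether should keep ether participation and alkene–cation side reactions slow.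

Step 8
Reactants: 16 spiro ketol (C5 hydroxyl free)
Product: 17 5-O-tert-butyldimethylsilyl ether of 16
Conditions: TBSOTf, 2,6-lutidine, CH2Cl2, −78 → 0 °C
Reagents that add atoms: tert-butyldimethylsilyl trifluoromethanesulfonate, CC(C)(C)[Si](C)(C)OS(=O)(=O)C(F)(F)F
Why: Silylation with the silyl triflate should cap the hindered secondary alcohol, which blocks retro-aldol cleavage of the β-hydroxy ketone and puts a large group on the C5 side of the C10 carbonyl.

Step 9
Reactants: 17 bis-silyl ether
Product: 18 primary alcohol at the C1 arm (C5 silyl ether and C10 ketone retained)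
Conditions: camphorsulfonic acid (10 mol%), MeOH/CH2Cl2, 0 °C
Reagents that add atoms: none
Why: Acid-catalysed methanolysis cleaves the unhindered primary silyl ether much faster than the neopentyl-type secondary one at C5 (selective desilylation).

Step 10
Reactants: 18 primary alcohol
Product: 19 C1 aldehyde with C10 ketone and C5 silyl ether
Conditions: DMP, CH2Cl2, 0 °C → rt
Reagents that add atoms: none
Why: Dess–Martin oxidation gives the aldehyde under near-neutral conditions, so C1, which is already trans to the C5 silyloxy group, should not epimerise.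

Step 11
Reactants: 19 keto aldehyde
Product: 20 diol with (10S) methyl carbinol at C10 and a 1-hydroxyethyl group at C1
Conditions: MeLi, CeCl3, THF, −78 → −40 °C
Reagents that add atoms: methyllithium, C[Li]
Why: Organocerium 1,2-addition to both carbonyls should deliver methyl to C10 axially from the C3 face, because in the chair with the C6 and C7 groups equatorial the axial C5 carbon and its silyloxy group close the other face, which leaves the C10 hydroxyl on the C5 side, while the arm carbinol forms as an inconsequential epimer mixture.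

Step 12
Reactants: 20 diol with allyl and isopropenyl groups
Product: 21 triol with 3-hydroxypropyl chain at C6
Conditions: Sia2BH (from BH3·SMe2 and 2-methylbut-2-ene), THF, 0 °C; then NaOH, H2O2, 0 °C → rt
Reagents that add atoms: hydrogen peroxide, OO
Why: Anti-Markovnikov hydroboration–oxidation with the hindered dialkylborane should take the monosubstituted allyl alkene and leave the more hindered 1,1-disubstituted isopropenyl alkene.

Step 13
Reactants: 21 triol
Product: 22 tert-butyldiphenylsilyl ether of the primary hydroxyl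
Conditions: TBDPSCl, imidazole, CH2Cl2, 0 °C
Reagents that add atoms: tert-butyl(chloro)diphenylsilane, CC(C)(C)[Si](Cl)(c1ccccc1)c1ccccc1
Why: Silylation with the bulky chlorosilane is selective for the primary alcohol over the α-branched secondary and the tertiary alcohol.

Step 14
Reactants: 22 silyl ether with isopropenyl group
Product: 24 keto enal with acetyl at C1 and 3-oxoprop-1-en-2-yl at C7, via allylic alcohol 23 (not isolated)
Conditions: SeO2 (0.5 equiv), t-BuOOH, CH2Cl2, rt; then DMP, CH2Cl2, rt
Reagents that add atoms: tert-butyl hydroperoxide, CC(C)(C)OO (terminal oxidant; its oxygen is passed on through selenium dioxide, O=[Se]=O)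
Why: Allylic oxidation with SeO2 (ene reaction, then [2,3]-sigmatropic shift) should hydroxylate the methyl group of the only alkene, and Dess–Martin oxidation then converts both the allylic alcohol and the arm carbinol to carbonyl groups.

Step 15
Reactants: 24 keto enal (2-substituted acrolein)
Product: 25 tetrasubstituted (Z)-enal, C7=C(CH3)CHO with formyl syn to C6
Conditions: RhCl3·3H2O (10 mol%), EtOH, 75 °C
Reagents that add atoms: none
Why: Rhodium hydride double-bond migration (hydrometalation of the methylene, β-hydride elimination of the C7 hydrogen) should move the alkene to the tetrasubstituted conjugated position under thermodynamic control, with the smaller formyl group on the side of the branched C6 to limit allylic 1,3-strain.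

Step 16
Reactants: 25 tetrasubstituted enal
Product: 26 dimethyl acetal of 25
Conditions: HC(OMe)3, pyridinium p-toluenesulfonate (10 mol%), MeOH, rt
Reagents that add atoms: trimethyl orthoformate, COC(OC)OC
Why: Acid-catalysed acetalisation is selective for the aldehyde over the hindered methyl ketone and masks the enal against the base of step 17 and the fluoride of step 22.

Step 17
Reactants: 26 acetal with methyl ketone
Product: 27 enol triflate, C1–C(OSO2CF3)=CH2
Conditions: KN(SiMe3)2 (2.2 equiv), THF, −78 °C; then N-(5-chloropyridin-2-yl)triflimide, −78 °C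
Reagents that add atoms: N-(5-chloropyridin-2-yl)-1,1,1-trifluoro-N-[(trifluoromethyl)sulfonyl]methanesulfonamide, FC(F)(F)S(=O)(=O)N(c1ccc(Cl)cn1)S(=O)(=O)C(F)(F)F
Why: Kinetic deprotonation of the methyl group by the bulky amide and O-sulfonylation of the enolate (enol triflate formation) should give the terminal triflate without touching C1, the second equivalent of base holding the tertiary hydroxyl as a hindered alkoxide that is not sulfonylated at this temperature.

Step 18
Reactants: 28 5-bromo-2-methylpent-2-ene; 29 prop-2-yn-1-ol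
Product: 32 (2Z)-3-iodo-2-(4-methylpent-3-en-1-yl)prop-2-en-1-ol, via Grignard reagent 30 (not isolated), via alkenylmagnesium alkoxide 31 (not isolated)
Conditions: 28, Mg, THF, rt; then 29, CuI (10 mol%), THF, −20 °C → rt; then I2, −78 → 0 °C
Reagents that add atoms: iodine, II
Why: Copper-catalysed anti-carbomagnesiation of the propargylic alkoxide puts the alkyl group on C2 and magnesium on C3 cis to the CH2O group in a chelate, and iodinolysis with retention should give the Z iodide.

Step 19
Reactants: 32 (2Z)-3-iodo-2-(4-methylpent-3-en-1-yl)prop-2-en-1-ol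
Product: 33 tert-butyl{[(2Z)-3-iodo-2-(4-methylpent-3-en-1-yl)prop-2-en-1-yl]oxy}dimethylsilane
Conditions: TBSCl, imidazole, CH2Cl2, 0 °C → rt
Reagents that add atoms: tert-butyl(chloro)dimethylsilane, CC(C)(C)[Si](C)(C)Cl
Why: Silylation of the primary allylic alcohol protects it for the two coupling steps.

Step 20
Reactants: 33 silyl-protected Z iodide; 34 (E)-1,2-bis(tributylstannyl)ethene
Product: 35 tert-butyl(dimethyl){[(2Z,4E)-2-(4-methylpent-3-en-1-yl)-5-(tributylstannyl)penta-2,4-dien-1-yl]oxy}silane
Conditions: 34 (3 equiv), PdCl2(MeCN)2 (5 mol%), DMF, rt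
Reagents that add atoms: none
Why: Stille coupling of the alkenyl iodide with an excess of the distannane should couple one tin terminus only and keep both alkene geometries.

Step 21
Reactants: 27 enol triflate; 35 dienylstannane
Product: 36 fully protected triene (three silyl ethers, dimethyl acetal, free tertiary hydroxyl)
Conditions: Pd(PPh3)4 (10 mol%), LiCl, THF, 60 °C
Reagents that add atoms: none
Why: Stille coupling of the enol triflate with the E alkenylstannane should form the bond between the 1,1-disubstituted alkene carbon and the diene with retention of all alkene geometries.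

Step 22
Reactants: 36 fully protected triene
Product: 38 target, (1S,4S,5S,6R,10S) in route locants with Z enal and E,Z diene, via tetraol acetal 37 (not isolated)
Conditions: Bu4NF, THF, 0 → 40 °C; then AcOH/H2O/THF, rt
Reagents that add atoms: water, O
Why: Fluoride desilylation removes the three silyl ethers while the acetal protects the enal from the basic fluoride, and mild aqueous acid then hydrolyses the allylic dimethyl acetal.

Compound list
1 | cyclopent-2-en-1-one | O=C1C=CCC1 | starting material
2 | isopropenylmagnesium bromide | CC(=C)[Mg]Br | starting material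
3 | allyl bromide | C=CCBr | starting material
4 | bromomagnesium (3S)-3-(prop-1-en-2-yl)cyclopent-1-en-1-olate (not isolated) | Br[Mg]OC1=C[C@@H](C(C)=C)CC1 | intermediate
5 | (2R,3S)-2-allyl-3-(prop-1-en-2-yl)cyclopentan-1-one | O=C1[C@H](CC=C)[C@@H](C(C)=C)CC1 | intermediate
6 | (chloromethyl)(isopropoxy)dimethylsilane | ClC[Si](C)(C)OC(C)C | starting material
7 | {[isopropoxy(dimethyl)silyl]methyl}magnesium chloride (not isolated) | CC(C)O[Si](C)(C)C[Mg]Cl | intermediate
8 | chloromagnesium (3R)-3-{[isopropoxy(dimethyl)silyl]methyl}cyclopent-1-en-1-olate (not isolated) | CC(C)O[Si](C)(C)C[C@@H]1CCC(O[Mg]Cl)=C1 | intermediate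
9 | (3R)-3-{[isopropoxy(dimethyl)silyl]methyl}cyclopent-1-en-1-yl trifluoromethanesulfonate | CC(C)O[Si](C)(C)C[C@@H]1CCC(OS(=O)(=O)C(F)(F)F)=C1 | intermediate
10 | (3R)-3-(hydroxymethyl)cyclopent-1-en-1-yl trifluoromethanesulfonate | OC[C@@H]1CCC(OS(=O)(=O)C(F)(F)F)=C1 | intermediate
11 | (3R)-3-({[tert-butyl(dimethyl)silyl]oxy}methyl)cyclopent-1-en-1-yl trifluoromethanesulfonate | CC(C)(C)[Si](C)(C)OC[C@@H]1CCC(OS(=O)(=O)C(F)(F)F)=C1 | intermediate
12 | tert-butyl(dimethyl){[(1R)-3-(trimethylstannyl)cyclopent-2-en-1-yl]methoxy}silane | CC(C)(C)[Si](C)(C)OC[C@@H]1CCC([Sn](C)(C)C)=C1 | intermediate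
13 | [(3R)-3-({[tert-butyl(dimethyl)silyl]oxy}methyl)cyclopent-1-en-1-yl]lithium (not isolated) | CC(C)(C)[Si](C)(C)OC[C@@H]1CCC([Li])=C1 | intermediate
14 | (1S,2R,3S)-2-allyl-1-[(3R)-3-({[tert-butyl(dimethyl)silyl]oxy}methyl)cyclopent-1-en-1-yl]-3-(prop-1-en-2-yl)cyclopentan-1-ol | CC(C)(C)[Si](C)(C)OC[C@@H]1CCC(=C1)[C@@]2(O)[C@H](CC=C)[C@@H](C(C)=C)CC2 | intermediate
15 | C4–C5 epoxide of 14, oxygen on the face opposite the C1 arm (not isolated) | CC(C)(C)[Si](C)(C)OC[C@@H]1CC[C@]2(O[C@@H]12)[C@@]3(O)[C@H](CC=C)[C@@H](C(C)=C)CC3 | intermediate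
16 | spiro ketol: C5 hydroxyl trans to the C1 arm, C4–C6 bond anti to the C5 oxygen, C6 allyl and C7 isopropenyl trans, C10 ketone | CC(C)(C)[Si](C)(C)OC[C@@H]1CC[C@]2([C@H](CC=C)[C@@H](C(C)=C)CCC2=O)[C@H]1O | intermediate
17 | 5-O-tert-butyldimethylsilyl ether of 16 | CC(C)(C)[Si](C)(C)OC[C@@H]1CC[C@]2([C@H](CC=C)[C@@H](C(C)=C)CCC2=O)[C@H]1O[Si](C)(C)C(C)(C)C | intermediate
18 | C1 hydroxymethyl ketone with C5 silyl ether | OC[C@@H]1CC[C@]2([C@H](CC=C)[C@@H](C(C)=C)CCC2=O)[C@H]1O[Si](C)(C)C(C)(C)C | intermediate
19 | C1 aldehyde with C10 ketone and C5 silyl ether | O=C[C@@H]1CC[C@]2([C@H](CC=C)[C@@H](C(C)=C)CCC2=O)[C@H]1O[Si](C)(C)C(C)(C)C | intermediate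
20 | diol: (10S) methyl carbinol with hydroxyl on the C5 side, 1-hydroxyethyl at C1 (epimers) | CC(O)[C@@H]1CC[C@]2([C@H](CC=C)[C@@H](C(C)=C)CC[C@]2(C)O)[C@H]1O[Si](C)(C)C(C)(C)C | intermediate
21 | triol with 3-hydroxypropyl chain at C6 | CC(O)[C@@H]1CC[C@]2([C@H](CCCO)[C@@H](C(C)=C)CC[C@]2(C)O)[C@H]1O[Si](C)(C)C(C)(C)C | intermediate
22 | tert-butyldiphenylsilyl ether of the chain hydroxyl of 21 | CC(O)[C@@H]1CC[C@]2([C@H](CCCO[Si](c3ccccc3)(c3ccccc3)C(C)(C)C)[C@@H](C(C)=C)CC[C@]2(C)O)[C@H]1O[Si](C)(C)C(C)(C)C | intermediate
23 | allylic alcohol, C7 3-hydroxyprop-1-en-2-yl (not isolated) | CC(O)[C@@H]1CC[C@]2([C@H](CCCO[Si](c3ccccc3)(c3ccccc3)C(C)(C)C)[C@@H](C(=C)CO)CC[C@]2(C)O)[C@H]1O[Si](C)(C)C(C)(C)C | intermediate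
24 | keto enal: C1 acetyl, C7 3-oxoprop-1-en-2-yl | CC(=O)[C@@H]1CC[C@]2([C@H](CCCO[Si](c3ccccc3)(c3ccccc3)C(C)(C)C)[C@@H](C(=C)C=O)CC[C@]2(C)O)[C@H]1O[Si](C)(C)C(C)(C)C | intermediate
25 | tetrasubstituted (Z)-enal, C7=C(CH3)CHO with formyl syn to C6 | CC(=O)[C@@H]1CC[C@]2([C@H](CCCO[Si](c3ccccc3)(c3ccccc3)C(C)(C)C)/C(=C(/C)C=O)CC[C@]2(C)O)[C@H]1O[Si](C)(C)C(C)(C)C | intermediate
26 | dimethyl acetal of 25 | CC(=O)[C@@H]1CC[C@]2([C@H](CCCO[Si](c3ccccc3)(c3ccccc3)C(C)(C)C)/C(=C(/C)C(OC)OC)CC[C@]2(C)O)[C@H]1O[Si](C)(C)C(C)(C)C | intermediate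
27 | enol triflate, C1–C(OSO2CF3)=CH2 | C=C(OS(=O)(=O)C(F)(F)F)[C@@H]1CC[C@]2([C@H](CCCO[Si](c3ccccc3)(c3ccccc3)C(C)(C)C)/C(=C(/C)C(OC)OC)CC[C@]2(C)O)[C@H]1O[Si](C)(C)C(C)(C)C | intermediate
28 | 5-bromo-2-methylpent-2-ene | CC(C)=CCCBr | starting material
29 | prop-2-yn-1-ol | C#CCO | starting material
30 | (4-methylpent-3-en-1-yl)magnesium bromide (not isolated) | CC(C)=CCC[Mg]Br | intermediate
31 | alkenylmagnesium alkoxide from anti-carbomagnesiation, magnesium cis to CH2O (not isolated) | Br[Mg]/C=C(/CCC=C(C)C)CO[Mg]Br | intermediate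
32 | (2Z)-3-iodo-2-(4-methylpent-3-en-1-yl)prop-2-en-1-ol | I/C=C(/CCC=C(C)C)CO | intermediate
33 | tert-butyl{[(2Z)-3-iodo-2-(4-methylpent-3-en-1-yl)prop-2-en-1-yl]oxy}dimethylsilane | I/C=C(/CCC=C(C)C)CO[Si](C)(C)C(C)(C)C | intermediate
34 | (E)-1,2-bis(tributylstannyl)ethene | CCCC[Sn](CCCC)(CCCC)/C=C/[Sn](CCCC)(CCCC)CCCC | starting material
35 | tert-butyl(dimethyl){[(2Z,4E)-2-(4-methylpent-3-en-1-yl)-5-(tributylstannyl)penta-2,4-dien-1-yl]oxy}silane | CCCC[Sn](CCCC)(CCCC)/C=C/C=C(/CCC=C(C)C)CO[Si](C)(C)C(C)(C)C | intermediate
36 | fully protected triene: three silyl ethers, dimethyl acetal, free C10 hydroxyl | C=C(/C=C/C=C(\CO[Si](C)(C)C(C)(C)C)CCC=C(C)C)[C@@H]1CC[C@]2([C@H](CCCO[Si](c3ccccc3)(c3ccccc3)C(C)(C)C)/C(=C(/C)C(OC)OC)CC[C@]2(C)O)[C@H]1O[Si](C)(C)C(C)(C)C | intermediate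
37 | tetraol dimethyl acetal (not isolated) | C=C(/C=C/C=C(\CO)CCC=C(C)C)[C@@H]1CC[C@]2([C@H](CCCO)/C(=C(/C)C(OC)OC)CC[C@]2(C)O)[C@H]1O | intermediate
38 | CNP0249558.1, (1S,4S,5S,6R,10S) in route locants, Z enal, E and Z diene bonds | C=C(/C=C/C=C(\CO)CCC=C(C)C)[C@@H]1CC[C@]2([C@H](CCCO)/C(=C(/C)C=O)CC[C@]2(C)O)[C@H]1O | target

Total step count: 22. Longest linear sequence: 18 steps (steps 2–17, 21 and 22, from cyclopent-2-en-1-one).

Steps most likely to fail

Step 7. Oxygen may be delivered to the face of the cyclopentene that carries the arm, C9 may migrate in place of C6, the C4 cation or the Lewis acid-activated ketone may be captured by the isopropenyl alkene, or the primary silyl ether may be lost under BF3. The fallback sets out from 14 and keeps the same bond construction but changes both control elements. Silylation (Me3SiCl, imidazole) should give the trimethylsilyl ether F1. Epoxidation without hydroxyl direction, by the Shi ketone with KHSO5 (catalyst enantiomer chosen to attack the face opposite the arm), should give the epoxy silyl ether F2, which is isolated and its configuration checked. TiCl4 in CH2Cl2 at −78 °C then triggers the rearrangement of the 2,3-epoxy silyl ether, in which the silyl ether is the electron-releasing group; aqueous work-up removes the silyl group and the route is rejoined at 16.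

Step 15. The double bond may migrate incompletely or too far (into the ring, which would scramble C6 through β,γ-isomers), the alkene geometry may settle on an unfavourable mixture, and the acid released from the rhodium salt may strip silyl ethers. The fallback sets out from 24 and replaces the equilibration by a reduction–dehydrogenation pair. 1,4-Hydrosilylation (Et3SiH, RhCl(PPh3)3 cat., THF, 50 °C) should give the triethylsilyl enol ether F3. Saegusa–Ito oxidation with Pd(OAc)2 in MeCN then removes the C7 hydrogen by β-hydride elimination, as 2-alkyl enol ethers give the more substituted enone, and returns the route at 25.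

Step 14. The ene step may abstract the ring hydrogen at C7 in place of a methyl hydrogen, which leads to a tertiary allylic alcohol, and the alcohol may be over-oxidised unevenly. The fallback sets out from 22 and fixes the regiochemistry by base-mediated elimination. Epoxidation of the only alkene (m-chloroperbenzoic acid, NaHCO3, CH2Cl2, 0 °C) should give the epoxide F4. Excess diethylaluminium 2,2,6,6-tetramethylpiperidide in toluene at 0 °C removes a methyl hydrogen in a syn-elimination and opens the epoxide to the allylic alcohol 23, where the route is rejoined; 23 is then oxidised as in the second stage of step 14.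

Further compounds
F1 | step 7 | trimethylsilyl ether of 14 | CC(C)(C)[Si](C)(C)OC[C@@H]1CCC(=C1)[C@@]2(O[Si](C)(C)C)[C@H](CC=C)[C@@H](C(C)=C)CC2
F2 | step 7 | C4–C5 epoxide of F1, oxygen on the face opposite the C1 arm | CC(C)(C)[Si](C)(C)OC[C@@H]1CC[C@]2(O[C@@H]12)[C@@]3(O[Si](C)(C)C)[C@H](CC=C)[C@@H](C(C)=C)CC3
F3 | step 15 | triethylsilyl enol ether from 1,4-hydrosilylation of 24 (E/Z mixture) | CC(=O)[C@@H]1CC[C@]2([C@H](CCCO[Si](c3ccccc3)(c3ccccc3)C(C)(C)C)[C@@H](C(C)=CO[Si](CC)(CC)CC)CC[C@]2(C)O)[C@H]1O[Si](C)(C)C(C)(C)C
F4 | step 14 | epoxide of the isopropenyl group of 22 (epimers at the oxirane carbon) | CC(O)[C@@H]1CC[C@]2([C@H](CCCO[Si](c3ccccc3)(c3ccccc3)C(C)(C)C)[C@@H](C3(C)CO3)CC[C@]2(C)O)[C@H]1O[Si](C)(C)C(C)(C)C
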